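**Strategy.** The route rests on cutting the pyranone of ring A (the coumarin unit with the free C7 hydroxyl) at C4–C4a and O1–C2. The key step exploits the 1,3-relationship of the two ring A oxygens: O1 (on C8a) and the C7 hydroxyl make the arene a resorcinol whose carbon C4a, next to C8a and para to C7, is doubly activated. C2–C3–C4 is brought in as a formylacetate that already carries the unit B aryloxy group on C3. One acid-mediated Pechmann condensation joins 2,4-dimethoxyresorcinol to ethyl 2-(isofraxidin-7-yloxy)-3-oxopropanoate, closes the lactone ring and gives the unprotected target directly.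

Key step: step 6

Remark: formyl ester 11 exists largely as its hydroxymethylene (enol) tautomer; it is drawn as the aldehyde, and its alpha carbon is not a defined stereocentre.
Remark: aldehyde 3 has no free hydroxyl ortho or para to the formyl group, so the aldehyde-to-phenol oxidation is run with a peracid (Baeyer–Villiger mode) and not with alkaline H2O2.
Remark: the free carbon C5 of resorcinol 5 is ortho and para to the two methoxy groups and therefore not deactivated; the selectivity argument in step 6 takes this into account.

**Step 1**
Reactants: 1 syringol (2,6-dimethoxyphenol)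
Product: 2 2,6-dimethoxyphenyl acetate
Conditions: Ac2O, Et3N, cat. DMAP, CH2Cl2, 0 °C → rt
Reagents that add atoms: acetic anhydride, CC(=O)OC(C)=O
Why: DMAP-catalysed O-acylation should work even at the flanked hydroxyl; the acetate mutes the hydroxyl as a para director, so the next electrophile is steered by the methoxy groups, and it shields this oxygen from the peracid of step 3.

**Step 2**
Reactants: 2 2,6-dimethoxyphenyl acetate
Product: 3 3-acetoxy-2,4-dimethoxybenzaldehyde
Conditions: Cl2CHOCH3, TiCl4, CH2Cl2, −10 → 0 °C; then ice/1 M HCl
Reagents that add atoms: dichloromethyl methyl ether, COC(Cl)Cl; water, O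
Why: Rieche formylation: the chloro(methoxy)carbenium ion should attack C3 (ortho to one methoxy group, para to the other) rather than C4 (only para to the weakly donating acetoxy group), as 1,2,3-trimethoxybenzene does, and hydrolysis of the alpha-chloro ether on work-up gives the aldehyde.

**Step 3**
Reactants: 3 3-acetoxy-2,4-dimethoxybenzaldehyde
Product: 5 2,4-dimethoxybenzene-1,3-diol, via aryl formate 4 (not isolated)
Conditions: mCPBA, CH2Cl2, 0 °C → rt; aq. Na2S2O3/NaHCO3 wash; then cat. K2CO3, degassed MeOH, rt, argon; dilute HCl work-up
Reagents that add atoms: 3-chloroperoxybenzoic acid (mCPBA), OOC(=O)c1cccc(Cl)c1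
Why: Baeyer–Villiger (Dakin-type) oxidation: the aryl group with ortho and para methoxy donors should migrate in the Criegee adduct to give formate 4, and base-catalysed methanolysis then removes formyl and acetyl groups together, with air excluded because the electron-rich phenoxide is prone to oxidation.

**Step 4**
Reactants: 6 isofraxidin (7-hydroxy-6,8-dimethoxy-2H-chromen-2-one); 7 ethyl bromoacetate
Product: 8 ethyl 2-[(6,8-dimethoxy-2-oxo-2H-chromen-7-yl)oxy]acetate
Conditions: K2CO3, DMF, 60 °C
Reagents that add atoms: none
Why: Williamson ether synthesis: the acidic 7-hydroxyl (vinylogous to the lactone carbonyl) is deprotonated by carbonate and its phenoxide should displace bromide from the primary alpha-halo ester by SN2, the lactone being inert to K2CO3 in dry DMF.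

**Step 5**
Reactants: 8 ethyl 2-[(6,8-dimethoxy-2-oxo-2H-chromen-7-yl)oxy]acetate; 9 ethyl formate
Product: 11 ethyl 2-[(6,8-dimethoxy-2-oxo-2H-chromen-7-yl)oxy]-3-oxopropanoate, via sodium enolate 10 (not isolated)
Conditions: NaH, HCO2Et (excess), cat. EtOH, THF, 0 °C → rt; then cold 1 M HCl to pH 3
Reagents that add atoms: none
Why: crossed Claisen condensation (C-formylation) with a non-enolisable formate, pulled forward by the stabilised enolate 10; acidification should give 11 as its enol and reclose any lactone of unit B opened by ethoxide.

**Step 6**
Reactants: 5 2,4-dimethoxybenzene-1,3-diol (1.2 equiv); 11 ethyl 2-[(6,8-dimethoxy-2-oxo-2H-chromen-7-yl)oxy]-3-oxopropanoate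
Product: 13 7-hydroxy-6,8-dimethoxy-3-[(6,8-dimethoxy-2-oxo-2H-chromen-7-yl)oxy]-2H-chromen-2-one, via benzylic hydroxy ester 12 (not isolated)
Conditions: CH3SO3H (neat), 0 °C → rt, argon; then ice-water, filtration, recrystallisation
Reagents that add atoms: none
Why: This is a Pechmann condensation with an alpha-substituted formylacetate, a known entry to 3-substituted 7-hydroxycoumarins: the protonated formyl group of 11 attacks C6 of 5 (the future C4a) in a Friedel–Crafts hydroxyalkylation to give 12, which loses water to the aryl acrylate. The flanking hydroxyl (future O1) then attacks the ester carbonyl in a 6-exo-trig acyl substitution, expelling ethanol and closing the aromatic pyranone of ring A; no stereocentre is created, since the two transient sp3 centres of 12 are flattened in the same flask. The site selectivity needed between the two free ring carbons of 5 should favour C6, which is ortho and para to the two hydroxyls, over C5, which is activated only by the methoxy groups (the one between the hydroxyls is twisted out of conjugation); only C6 has a neighbouring hydroxyl, so no isomeric coumarin can form. Coumarin rather than chromone is secured because the aldehyde is far more electrophilic than the ester and therefore makes the carbon–carbon bond. The usual acid cyclodehydration of alpha-aryloxy beta-oxo esters to benzofuran-2-carboxylates is shut off because both carbons ortho to the ether oxygen of unit B carry methoxy groups. The C7 hydroxyl needs no protection, because it has no free ortho carbon and its transesterification is reversible and unproductive.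

**Compound list**
1 | syringol (2,6-dimethoxyphenol) | COc1cccc(OC)c1O | starting material
2 | 2,6-dimethoxyphenyl acetate | COc1cccc(OC)c1OC(C)=O | intermediate
3 | 3-acetoxy-2,4-dimethoxybenzaldehyde | COc1ccc(C=O)c(OC)c1OC(C)=O | intermediate
4 | 3-acetoxy-2,4-dimethoxyphenyl formate (aryl formate) | COc1ccc(OC=O)c(OC)c1OC(C)=O | intermediate (not isolated)
5 | 2,4-dimethoxybenzene-1,3-diol (2,4-dimethoxyresorcinol) | COc1ccc(O)c(OC)c1O | intermediate
6 | isofraxidin (7-hydroxy-6,8-dimethoxy-2H-chromen-2-one) | COc1cc2ccc(=O)oc2c(OC)c1O | starting material
7 | ethyl bromoacetate | CCOC(=O)CBr | starting material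
8 | ethyl 2-[(6,8-dimethoxy-2-oxo-2H-chromen-7-yl)oxy]acetate | CCOC(=O)COc1c(OC)cc2ccc(=O)oc2c1OC | intermediate
9 | ethyl formate | CCOC=O | starting material
10 | sodium 3-ethoxy-2-[(6,8-dimethoxy-2-oxo-2H-chromen-7-yl)oxy]-3-oxoprop-1-en-1-olate (sodium enolate of 11; double-bond geometry not defined) | CCOC(=O)C(=C[O-])Oc1c(OC)cc2ccc(=O)oc2c1OC.[Na+] | intermediate (not isolated)
11 | ethyl 2-[(6,8-dimethoxy-2-oxo-2H-chromen-7-yl)oxy]-3-oxopropanoate (aldehyde tautomer drawn; enolised, no defined stereocentre) | CCOC(=O)C(C=O)Oc1c(OC)cc2ccc(=O)oc2c1OC | intermediate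
12 | ethyl 3-(2,4-dihydroxy-3,5-dimethoxyphenyl)-3-hydroxy-2-[(6,8-dimethoxy-2-oxo-2H-chromen-7-yl)oxy]propanoate (mixture of diastereomers; both centres are lost in the same flask) | CCOC(=O)C(Oc1c(OC)cc2ccc(=O)oc2c1OC)C(O)c1cc(OC)c(O)c(OC)c1O | intermediate (not isolated)
13 | 7-hydroxy-6,8-dimethoxy-3-[(6,8-dimethoxy-2-oxo-2H-chromen-7-yl)oxy]-2H-chromen-2-one (achiral) | COc1cc2cc(Oc3c(OC)cc4ccc(=O)oc4c3OC)c(=O)oc2c(OC)c1O | target

**Step count.** Total: 6 steps. Longest linear sequence: 4 steps (steps 1, 2, 3, 6 from syringol); the isofraxidin branch has 3 (steps 4, 5, 6).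

**Steps most likely to fail**

Step 6. The Friedel–Crafts attack may go in part to the methoxy-activated carbon C5 of 5, which cannot lactonise. The formyl carbon may also be arylated twice by 5, or the enol 11 may self-condense in the acid faster than it couples. The fallback is a Perkin-type assembly of ring A, setting out from 5 and 8 and coming back at 13. Resorcinol 5 is formylated strictly ortho to a hydroxyl with MgCl2, Et3N and paraformaldehyde in MeCN, giving 2,4-dihydroxy-3,5-dimethoxybenzaldehyde F1; C6 is the only free carbon next to a hydroxyl. Ester 8 is hydrolysed with LiOH in aqueous THF and then acidified, which recloses the lactone, giving 2-[(6,8-dimethoxy-2-oxo-2H-chromen-7-yl)oxy]acetic acid F2. Heating F1 and F2 in Ac2O with Et3N (Perkin–Oglialoro condensation, the standard entry to 3-aryloxycoumarins) should give 6,8-dimethoxy-3-[(6,8-dimethoxy-2-oxo-2H-chromen-7-yl)oxy]-2-oxo-2H-chromen-7-yl acetate F3. Mild acidic methanolysis (HCl in MeOH) then frees the C7 hydroxyl to give 13.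

Step 5. Ethoxide or the ester enolate may add to the lactone or to the C3–C4 double bond of unit B, or the formyl group may be lost again (retro-Claisen) during acidification. The fallback sets out from 8 and comes back at 11. Neutral aminomethylenation with tert-butoxybis(dimethylamino)methane in toluene at 90 °C should give ethyl 3-(dimethylamino)-2-[(6,8-dimethoxy-2-oxo-2H-chromen-7-yl)oxy]prop-2-enoate F4. Its enamine is hydrolysed with 1 M HCl in THF at rt to 11.

Step 2. The electrophile may enter para to the acetoxy group (C4) instead of at C3, or TiCl4 may strip the acetyl group or the neighbouring methyl ether. The fallback sets out from 1 and comes back at 5, bypassing steps 2 and 3. Syringol is protected with MOMCl and iPr2NEt as 1,3-dimethoxy-2-(methoxymethoxy)benzene F5. Directed ortho-lithiation with n-BuLi/TMEDA in THF at 0 °C should occur next to a methoxy group, the only kind of ring position with an ortho director. Quenching with B(OMe)3 and oxidation with H2O2/NaOH gives 2,4-dimethoxy-3-(methoxymethoxy)phenol F6. HCl in MeOH then removes the acetal to give 5.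

**Further compounds**
F1 | step 6 | 2,4-dihydroxy-3,5-dimethoxybenzaldehyde | COc1cc(C=O)c(O)c(OC)c1O
F2 | step 6 | 2-[(6,8-dimethoxy-2-oxo-2H-chromen-7-yl)oxy]acetic acid | OC(=O)COc1c(OC)cc2ccc(=O)oc2c1OC
F3 | step 6 | 6,8-dimethoxy-3-[(6,8-dimethoxy-2-oxo-2H-chromen-7-yl)oxy]-2-oxo-2H-chromen-7-yl acetate | COc1cc2cc(Oc3c(OC)cc4ccc(=O)oc4c3OC)c(=O)oc2c(OC)c1OC(C)=O
F4 | step 5 | ethyl 3-(dimethylamino)-2-[(6,8-dimethoxy-2-oxo-2H-chromen-7-yl)oxy]prop-2-enoate | CCOC(=O)C(=CN(C)C)Oc1c(OC)cc2ccc(=O)oc2c1OC
F5 | step 2 | 1,3-dimethoxy-2-(methoxymethoxy)benzene | COCOc1c(OC)cccc1OC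
F6 | step 2 | 2,4-dimethoxy-3-(methoxymethoxy)phenol | COCOc1c(OC)ccc(O)c1OC
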